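**Retrosynthetic overview**
- The butenolide ring is closed last: Pd/Cu coupling of a terminal (E)-enynol with (Z)-3-iodobut-2-enoic acid, then 5-exo-dig lactonisation.
- Key step: a [3,3]-sigmatropic 1,3-transposition of an allyl perrhenate turns a secondary enynyl carbinol into the (E)-2-substituted enynol. It forms the C–O bond of the CH2OH group and sets the trisubstituted alkene.
- The carbinol comes from an sp3–sp2 Negishi coupling of a homodrimenylzinc iodide with a 2-bromo-enynol (2-bromoacrolein plus a silylacetylide).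
- The iodide comes from (+)-sclareolide (acid methanolysis to the C8=C9 alkene, reduction, iodination).
- Ring order: rings A and B and both stereocentres are bought with sclareolide; the butenolide is the only ring made.

Assumption: 2-bromoacrolein is bought (stabilised) and used fresh; the carbinol centre made in step 4 is not in the target, is carried as a mixture and is erased in step 6.
Abbreviation: Oct = (4aS,8aS)-2,5,5,8a-tetramethyl-3,4,4a,5,6,7,8,8a-octahydronaphthalen-1-yl (the ring A/B unit with the C8=C9 alkene, attached through C9).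

**Step 1**
Reactants: 1 (+)-sclareolide
Product: 2 methyl 2-(Oct)acetate
Conditions: conc. H2SO4, MeOH, reflux; AgNO3–SiO2 chromatography
Reagents that add atoms: methanol (CO)
Why: Acid-mediated alkyl–oxygen fission of the tertiary lactone (E1 elimination) with Fischer esterification, run to thermodynamic control, should favour the tetrasubstituted C8=C9 alkene, and the two ring-fusion stereocentres bought with 1 are not touched.

**Step 2**
Reactants: 2 methyl 2-(Oct)acetate
Product: 3 2-(Oct)ethan-1-ol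
Conditions: LiAlH4, THF, 0 °C to rt; H2O, aq. NaOH work-up
Reagents that add atoms: none
Why: Hydride reduction of the ester to the primary alcohol leaves the alkene and both stereocentres alone.

**Step 3**
Reactants: 3 2-(Oct)ethan-1-ol
Product: 4 2-(Oct)ethyl iodide
Conditions: I2, PPh3, imidazole, CH2Cl2, 0 °C to rt
Reagents that add atoms: iodine (II)
Why: Appel-type iodination (SN2 on the alkoxyphosphonium ion) of an unhindered primary alcohol under non-ionising conditions, so the homoallylic alkene does not take part.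

**Step 4**
Reactants: 5 2-bromoacrolein; 6 (triisopropylsilyl)acetylene
Product: 8 racemic 2-bromo-5-(triisopropylsilyl)pent-1-en-4-yn-3-ol, via lithium (triisopropylsilyl)acetylide 7 (not isolated)
Conditions: 6, n-BuLi, THF, −78 °C; then 5, −78 °C; H2O
Reagents that add atoms: none
Why: 1,2-Addition of the hard lithium acetylide to the enal carbonyl gives the carbinol as a racemate, which is acceptable because this centre is destroyed in step 6.

**Step 5**
Reactants: 4 2-(Oct)ethyl iodide; 8 racemic 2-bromo-5-(triisopropylsilyl)pent-1-en-4-yn-3-ol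
Product: 10 2-[2-(Oct)ethyl]-5-(triisopropylsilyl)pent-1-en-4-yn-3-ol (1:1 carbinol epimers), via [2-(Oct)ethyl]zinc iodide 9 (not isolated)
Conditions: 4, Zn dust, LiCl, THF, 40 °C; then 8, Pd(OAc)2 (2 mol %), SPhos (4 mol %), THF, 25 °C
Reagents that add atoms: none
Why: Zinc insertion into the primary C–I bond followed by Negishi sp3–sp2 cross-coupling at the vinyl bromide joins C12 to C13; the alkylzinc halide is not basic enough to be quenched quickly by the free carbinol, and the two epimers converge in step 6.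

**Step 6**
Reactants: 10 2-[2-(Oct)ethyl]-5-(triisopropylsilyl)pent-1-en-4-yn-3-ol
Product: 13 (E)-2-[2-(Oct)ethyl]-5-(triisopropylsilyl)pent-2-en-4-yn-1-ol, via secondary allylic perrhenate 11 (not isolated), via primary allylic perrhenate 12 (not isolated)
Conditions: Ph3SiOReO3 (5 mol %), Et2O, −50 to −20 °C; Et3N quench
Reagents that add atoms: none
Why: The carbinol exchanges onto rhenium and the allyl perrhenate undergoes a [3,3]-sigmatropic 1,3-transposition through a chair transition state with the silylalkynyl group pseudo-equatorial, so the new C–O bond forms at the former methylene carbon and the trisubstituted alkene appears E (alkyne trans to CH2OH), driven by enyne conjugation while the bulky silyl group disfavours the competing propargylic shift.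

**Step 7**
Reactants: 13 (E)-2-[2-(Oct)ethyl]-5-(triisopropylsilyl)pent-2-en-4-yn-1-ol
Product: 14 (E)-2-[2-(Oct)ethyl]pent-2-en-4-yn-1-ol
Conditions: Bu4NF, THF, 0 °C
Reagents that add atoms: none
Why: Fluoride-induced protodesilylation of the alkynylsilane frees the terminal alkyne without touching the alkene geometry.

**Step 8**
Reactants: 15 but-2-ynoic acid
Product: 16 (Z)-3-iodobut-2-enoic acid
Conditions: NaI, AcOH, 115 °C
Reagents that add atoms: sodium iodide ([Na+].[I-])
Why: Conjugate anti-hydroiodination of the ynoic acid puts iodine at C3 cis to the carboxyl group.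

**Step 9**
Reactants: 14 (E)-2-[2-(Oct)ethyl]pent-2-en-4-yn-1-ol; 16 (Z)-3-iodobut-2-enoic acid
Product: 18 (5Z)-5-{(2E)-3-(hydroxymethyl)-5-(Oct)pent-2-en-1-ylidene}-4-methylfuran-2(5H)-one (CNP0288110.2), via (2Z,6E)-dienynoic acid 17 (not isolated)
Conditions: Pd(PPh3)4 (5 mol %), CuI (10 mol %), Et3N, MeCN, 25 °C, dark
Reagents that add atoms: none
Why: Sonogashira coupling at the vinyl iodide gives the (Z)-enynoic acid, whose carboxylate adds 5-exo-dig and anti across the metal-activated alkyne before protodemetalation, closing the butenolide with the Z exocyclic alkene while the E alkene and the ring-fusion centres are unaffected.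

**Compound list** (Oct as defined above)

1 | (+)-sclareolide, (3aR,5aS,9aS,9bR)-3a,6,6,9a-tetramethyldecahydronaphtho[2,1-b]furan-2(1H)-one | C[C@]12CCCC([C@@H]1CC[C@@]3([C@@H]2CC(=O)O3)C)(C)C | starting material
2 | methyl 2-(Oct)acetate | COC(=O)CC1=C(C)CC[C@H]2C(C)(C)CCC[C@]12C | intermediate
3 | 2-(Oct)ethan-1-ol | OCCC1=C(C)CC[C@H]2C(C)(C)CCC[C@]12C | intermediate
4 | 2-(Oct)ethyl iodide | ICCC1=C(C)CC[C@H]2C(C)(C)CCC[C@]12C | intermediate
5 | 2-bromoacrolein (2-bromoprop-2-enal) | C=C(Br)C=O | starting material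
6 | (triisopropylsilyl)acetylene | C#C[Si](C(C)C)(C(C)C)C(C)C | starting material
7 | lithium (triisopropylsilyl)acetylide | [Li]C#C[Si](C(C)C)(C(C)C)C(C)C | intermediate
8 | racemic 2-bromo-5-(triisopropylsilyl)pent-1-en-4-yn-3-ol | C=C(Br)C(O)C#C[Si](C(C)C)(C(C)C)C(C)C | intermediate
9 | [2-(Oct)ethyl]zinc iodide | I[Zn]CCC1=C(C)CC[C@H]2C(C)(C)CCC[C@]12C | intermediate
10 | 2-[2-(Oct)ethyl]-5-(triisopropylsilyl)pent-1-en-4-yn-3-ol (carbinol epimers) | C=C(CCC1=C(C)CC[C@H]2C(C)(C)CCC[C@]12C)C(O)C#C[Si](C(C)C)(C(C)C)C(C)C | intermediate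
11 | perrhenate ester of 10 (secondary allylic perrhenate) | C=C(CCC1=C(C)CC[C@H]2C(C)(C)CCC[C@]12C)C(O[Re](=O)(=O)=O)C#C[Si](C(C)C)(C(C)C)C(C)C | intermediate
12 | perrhenate ester of 13 (primary allylic perrhenate, E) | O=[Re](=O)(=O)OC/C(CCC1=C(C)CC[C@H]2C(C)(C)CCC[C@]12C)=C/C#C[Si](C(C)C)(C(C)C)C(C)C | intermediate
13 | (E)-2-[2-(Oct)ethyl]-5-(triisopropylsilyl)pent-2-en-4-yn-1-ol | OC/C(CCC1=C(C)CC[C@H]2C(C)(C)CCC[C@]12C)=C/C#C[Si](C(C)C)(C(C)C)C(C)C | intermediate
14 | (E)-2-[2-(Oct)ethyl]pent-2-en-4-yn-1-ol | OC/C(CCC1=C(C)CC[C@H]2C(C)(C)CCC[C@]12C)=C/C#C | intermediate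
15 | but-2-ynoic acid | CC#CC(=O)O | starting material
16 | (Z)-3-iodobut-2-enoic acid | C/C(I)=C/C(=O)O | intermediate
17 | (2Z,6E)-7-(hydroxymethyl)-3-methyl-9-(Oct)nona-2,6-dien-4-ynoic acid | OC(=O)/C=C(/C)C#C\C=C(\CO)CCC1=C(C)CC[C@H]2C(C)(C)CCC[C@]12C | intermediate
18 | (5Z)-5-{(2E)-3-(hydroxymethyl)-5-(Oct)pent-2-en-1-ylidene}-4-methylfuran-2(5H)-one | CC1=CC(=O)O/C1=C\C=C(\CO)CCC1=C(C)CC[C@H]2C(C)(C)CCC[C@]12C | target

**Step count**
Total: 9 steps. Longest linear sequence: 7 steps (1, 2, 3, 5, 6, 7, 9); steps 4 and 8 make the two small partners.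

**Three steps most likely to fail**

Step 1. The elimination can give the C7=C8 and exocyclic alkene isomers alongside the wanted C8=C9 ester, and they are hard to separate. The fallback sets out from 1 and comes back at 3; it fixes the alkene position by an allylic reductive cleavage instead of an acid elimination. Enolate selenenylation of 1 (LiN(i-Pr)2, PhSeBr, THF, −78 °C) gives 11-(phenylselanyl)sclareolide F1. H2O2 and pyridine oxidise it to the selenoxide F2, which eliminates in the flask to the C9=C11 butenolide 9(11)-dehydrosclareolide F3. SmI2 in THF–HMPA (or Zn in AcOH) cleaves the allylic C8–O bond, and protonation of the dienolate at C11 gives 2-(Oct)acetic acid F4 with the alkene only at C8=C9. LiAlH4 reduces F4 to 3.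

Step 5. The free carbinol of 8 may consume the zinc reagent, or the coupling may stall. The fallback sets out from 4 and comes back at 10; it builds C12–C13 by SN2 alkynylation and C13–C14 by carbonyl addition. LiC≡CH·H2NCH2CH2NH2 in DMSO converts 4 into 4-(Oct)but-1-yne F5. Bromoboration with B-bromo-9-borabicyclo[3.3.1]nonane followed by AcOH gives the Markovnikov vinyl bromide 2-bromo-4-(Oct)but-1-ene F6. Exchange with t-BuLi (Et2O, −78 °C) gives [4-(Oct)but-1-en-2-yl]lithium F7, which adds to 3-(triisopropylsilyl)propynal to give 10.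

Step 6. The perrhenate shift may give E/Z mixtures on equilibration, or ionise to a cation that the C8=C9 alkene can trap. The fallback sets out from 8 (with the zinc reagent 9) and comes back at 13; it replaces the metal-oxo [3,3] shift by a kinetically controlled sulfoxide–sulfenate [2,3] shift (Mislow–Evans), which has no cationic intermediate. PhSSPh and PBu3 convert 8 into 2-bromo-3-(phenylsulfanyl)-5-(triisopropylsilyl)pent-1-en-4-yne F8. Negishi coupling with 9 gives 2-[2-(Oct)ethyl]-3-(phenylsulfanyl)-5-(triisopropylsilyl)pent-1-en-4-yne F9. NaIO4 (MeOH–THF–H2O, 0 °C) oxidises sulfur only, giving the allylic sulfoxide F10. In MeOH with PhSH and Et3N at 25 °C, F10 equilibrates by [2,3] shift with the (E)-allylic benzenesulfenate F11, which the thiol cleaves to 13.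

**Further compounds**

F1 | step 1 | 11-(phenylselanyl)sclareolide | C[C@]12CCCC([C@@H]1CC[C@@]3([C@@H]2C([Se]c4ccccc4)C(=O)O3)C)(C)C
F2 | step 1 | selenoxide of 11-(phenylselanyl)sclareolide (not isolated) | C[C@]12CCCC([C@@H]1CC[C@@]3([C@@H]2C([Se](=O)c4ccccc4)C(=O)O3)C)(C)C
F3 | step 1 | 9(11)-dehydrosclareolide (C9=C11 butenolide) | C[C@]12CCCC([C@@H]1CC[C@@]3(C2=CC(=O)O3)C)(C)C
F4 | step 1 | 2-(Oct)acetic acid | OC(=O)CC1=C(C)CC[C@H]2C(C)(C)CCC[C@]12C
F5 | step 5 | 4-(Oct)but-1-yne | C#CCCC1=C(C)CC[C@H]2C(C)(C)CCC[C@]12C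
F6 | step 5 | 2-bromo-4-(Oct)but-1-ene | C=C(Br)CCC1=C(C)CC[C@H]2C(C)(C)CCC[C@]12C
F7 | step 5 | [4-(Oct)but-1-en-2-yl]lithium (not isolated) | C=C([Li])CCC1=C(C)CC[C@H]2C(C)(C)CCC[C@]12C
F8 | step 6 | 2-bromo-3-(phenylsulfanyl)-5-(triisopropylsilyl)pent-1-en-4-yne | C=C(Br)C(Sc1ccccc1)C#C[Si](C(C)C)(C(C)C)C(C)C
F9 | step 6 | 2-[2-(Oct)ethyl]-3-(phenylsulfanyl)-5-(triisopropylsilyl)pent-1-en-4-yne | C=C(CCC1=C(C)CC[C@H]2C(C)(C)CCC[C@]12C)C(Sc3ccccc3)C#C[Si](C(C)C)(C(C)C)C(C)C
F10 | step 6 | 2-[2-(Oct)ethyl]-3-(phenylsulfinyl)-5-(triisopropylsilyl)pent-1-en-4-yne | C=C(CCC1=C(C)CC[C@H]2C(C)(C)CCC[C@]12C)C(C#C[Si](C(C)C)(C(C)C)C(C)C)S(=O)c3ccccc3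
F11 | step 6 | (E)-2-[2-(Oct)ethyl]-5-(triisopropylsilyl)pent-2-en-4-yn-1-yl benzenesulfenate (not isolated) | CC(C)[Si](C(C)C)(C(C)C)C#C\C=C(\COSc3ccccc3)CCC1=C(C)CC[C@H]2C(C)(C)CCC[C@]12C
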